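**Retrosynthetic overview**

- Ring A is closed last. In benzofuran numbering ring A is C3a–C4–C5–C6–C7–C7a, and C4 and C7 are the ester carbon and the 2-methyl carbon of a 2-methyl-4,5-dihydrofuran-3-carboxylate (ring B = O1, C2, C3, C3a, C7a). Ring A therefore lacks only C5–C6, which phenyl vinyl sulfone supplies in an anionic Michael–Dieckmann annulation (C6–C7, then C4–C5); the sulfonyl group is then removed and C5 hydroxylated.
- Ring B is made first from methyl acetoacetate and an epoxy iodide: C3–C3a by C-alkylation, O1–C2 by 5-exo opening of the epoxide by the enolate oxygen with inversion at C2.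
- Side chain: the C3'–C4' bond comes from a B-alkyl Suzuki–Miyaura coupling with (Z)-3-iodobut-2-en-1-ol; C4' comes from a Wittig methylenation.
- Stereocentres: two Sharpless epoxidations with D-(−)-diethyl tartrate set C6'/C7' (after hydrolysis with inversion at C7') and C2/C3'; an oxaziridine hydroxylation sets C5. All hydroxyls travel as triethylsilyl ethers and are freed by one fluoride step.

Key step: step 12

Remark: the side chain is numbered C1' (= ring C3), C2' (= ring C2) and C3' to C11' outwards. The target is read from the SMILES string as 2S,5R in the bicycle and 3'S,6'R,7'S in the chain.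

**Route**

Step 1
Reactants: 1 geraniol
Product: 2 (2R,3R)-2,3-epoxygeraniol, [(2R,3R)-3-methyl-3-(4-methylpent-3-en-1-yl)oxiran-2-yl]methanol
Conditions: Ti(OiPr)4 (5 mol %), D-(−)-diethyl tartrate (6 mol %), t-BuOOH, 4 Å MS, CH2Cl2, −20 °C
Reagents that add atoms: tert-butyl hydroperoxide, CC(C)(C)OO
Why: Sharpless asymmetric epoxidation acts only on the allylic-alcohol double bond, so the 6,7-alkene is left alone, and the D-(−)-tartrate catalyst should deliver oxygen to the face that gives the 2R,3R epoxide.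

Step 2
Reactants: 2 (2R,3R)-2,3-epoxygeraniol
Product: 3 (2R,3S)-3,7-dimethyloct-6-ene-1,2,3-triol
Conditions: HClO4 (5 mol %), THF/H2O (3:1), 0 °C to rt
Reagents that add atoms: water, O
Why: In this acid-catalysed epoxide hydrolysis water should attack the tertiary C3 with inversion while the C2–O bond is kept, which gives the unlike (6'R,7'S) diol pair of the target.

Step 3
Reactants: 3 (2R,3S)-3,7-dimethyloct-6-ene-1,2,3-triol
Product: 4 (2R,3S)-3,7-dimethyl-1,2,3-tris(triethylsilyloxy)oct-6-ene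
Conditions: Et3SiOTf (3.6 equiv), 2,6-lutidine, CH2Cl2, −78 °C to 0 °C
Reagents that add atoms: triethylsilyl trifluoromethanesulfonate, CC[Si](CC)(CC)OS(=O)(=O)C(F)(F)F
Why: Silylation with the silyl triflate and 2,6-lutidine is strong enough to cap the tertiary hydroxyl together with the primary and secondary ones in one operation.

Step 4
Reactants: 4 (2R,3S)-3,7-dimethyl-1,2,3-tris(triethylsilyloxy)oct-6-ene
Product: 5 (2S,3S)-3,7-dimethyl-2,3-bis(triethylsilyloxy)oct-6-enal
Conditions: (COCl)2, DMSO, CH2Cl2, −78 °C to −40 °C; Et3N, −78 °C to rt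
Reagents that add atoms: none
Why: Under Swern conditions the chlorosulfonium species cleaves the unhindered primary triethylsilyl ether and oxidises it directly to the aldehyde, while the secondary and tertiary silyl ethers are too hindered to react at low temperature (the change of descriptor at C2 is only a change of priorities).

Step 5
Reactants: 5 (2S,3S)-3,7-dimethyl-2,3-bis(triethylsilyloxy)oct-6-enal
Product: 6 (3R,4S)-4,8-dimethyl-3,4-bis(triethylsilyloxy)nona-1,7-diene
Conditions: Ph3PCH3Br, KN(SiMe3)2, THF, 0 °C; then 5, −78 °C to 0 °C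
Reagents that add atoms: methyltriphenylphosphonium bromide, C[P+](c1ccccc1)(c1ccccc1)c1ccccc1.[Br-]
Why: Wittig methylenation with the non-stabilised ylide at low temperature adds C4' and should not epimerise the α-silyloxy centre C6'.

Step 6
Reactants: 7 but-2-yn-1-ol
Product: 9 (Z)-3-iodobut-2-en-1-ol, via cyclic alkenylalanate 8 (not isolated)
Conditions: NaAlH2(OCH2CH2OMe)2, THF, 0 °C to rt; then I2, −78 °C to 0 °C
Reagents that add atoms: iodine, II
Why: Hydroxyl-directed trans-hydroalumination of the propargylic alcohol places aluminium on C3 cis to the carbinol carbon in a five-membered alanate, and iodinolysis with retention should give only the Z iodide.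

Step 7
Reactants: 6 (3R,4S)-4,8-dimethyl-3,4-bis(triethylsilyloxy)nona-1,7-diene; 9 (Z)-3-iodobut-2-en-1-ol
Product: 11 (2Z,6R,7S)-3,7,11-trimethyl-6,7-bis(triethylsilyloxy)dodeca-2,10-dien-1-ol, via B-alkyl-9-BBN borane 10 (not isolated)
Conditions: 9-BBN, THF, rt; then 9, PdCl2(dppf) (5 mol %), AsPh3, Cs2CO3, DMF/H2O, rt
Reagents that add atoms: none
Why: 9-BBN hydroborates the monosubstituted alkene at its terminus much faster than the trisubstituted one, and the B-alkyl Suzuki–Miyaura coupling forms the C3'–C4' bond with retention of the Z geometry of the alkenyl iodide.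

Step 8
Reactants: 11 (2Z,6R,7S)-3,7,11-trimethyl-6,7-bis(triethylsilyloxy)dodeca-2,10-dien-1-ol
Product: 12 (2R,3S,6R,7S)-2,3-epoxy-3,7,11-trimethyl-6,7-bis(triethylsilyloxy)dodec-10-en-1-ol
Conditions: Ti(OiPr)4 (10 mol %), D-(−)-diethyl tartrate (12 mol %), t-BuOOH, 4 Å MS, CH2Cl2, −20 °C
Reagents that add atoms: tert-butyl hydroperoxide, CC(C)(C)OO
Why: Sharpless asymmetric epoxidation again touches only the allylic-alcohol alkene, and with D-(−)-tartrate the Z olefin should give the 2R,3S epoxide under reagent control, independent of the remote C6 and C7 centres.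

Step 9
Reactants: 12 (2R,3S,6R,7S)-2,3-epoxy-3,7,11-trimethyl-6,7-bis(triethylsilyloxy)dodec-10-en-1-ol
Product: 13 (2S,3S,6R,7S)-2,3-epoxy-1-iodo-3,7,11-trimethyl-6,7-bis(triethylsilyloxy)dodec-10-ene
Conditions: I2, PPh3, imidazole, CH2Cl2, 0 °C
Reagents that add atoms: iodine, II
Why: Appel-type iodination converts the primary alcohol into the iodide by SN2 at C1 under buffered conditions that leave the epoxide and the silyl ethers intact (the C2 descriptor changes by priority only).

Step 10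
Reactants: 13 (2S,3S,6R,7S)-2,3-epoxy-1-iodo-3,7,11-trimethyl-6,7-bis(triethylsilyloxy)dodec-10-ene; 14 methyl acetoacetate
Product: 16 methyl (5S)-5-[(2S,5R,6S)-2-hydroxy-6,10-dimethyl-5,6-bis(triethylsilyloxy)undec-9-en-2-yl]-2-methyl-4,5-dihydrofuran-3-carboxylate, via C-alkylated epoxy keto ester 15 (not isolated)
Conditions: 14 (2 equiv), Cs2CO3, DMF, rt, then 60 °C
Reagents that add atoms: none
Why: The soft acetoacetate enolate is C-alkylated by the primary iodide (SN2), and the enolate of the resulting keto ester should then open the epoxide through oxygen at the nearer carbon C2' (5-exo-tet, inversion), which closes ring B, sets C2 as S and frees the C3' oxygen with its configuration retained; the exo mode, the hindered tertiary C3' and the polar aprotic medium favour this over six-membered or carbon-centred closure.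

Step 11
Reactants: 16 methyl (5S)-5-[(2S,5R,6S)-2-hydroxy-6,10-dimethyl-5,6-bis(triethylsilyloxy)undec-9-en-2-yl]-2-methyl-4,5-dihydrofuran-3-carboxylate
Product: 17 methyl (5S)-2-methyl-5-[(2S,5R,6S)-6,10-dimethyl-2,5,6-tris(triethylsilyloxy)undec-9-en-2-yl]-4,5-dihydrofuran-3-carboxylate
Conditions: Et3SiOTf, 2,6-lutidine, CH2Cl2, −78 °C to 0 °C
Reagents that add atoms: triethylsilyl trifluoromethanesulfonate, CC[Si](CC)(CC)OS(=O)(=O)C(F)(F)F
Why: Silylation of the tertiary alcohol with the silyl triflate removes the last acidic proton before the strong-base step, and any silyl migration in step 10 converges on the same tris-silyl ether.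

Step 12
Reactants: 17 methyl (5S)-2-methyl-5-[(2S,5R,6S)-6,10-dimethyl-2,5,6-tris(triethylsilyloxy)undec-9-en-2-yl]-4,5-dihydrofuran-3-carboxylate; 18 phenyl vinyl sulfone
Product: 21 (2S)-2-[(2S,5R,6S)-6,10-dimethyl-2,5,6-tris(triethylsilyloxy)undec-9-en-2-yl]-5-(phenylsulfonyl)-2,3,6,7-tetrahydro-1-benzofuran-4(5H)-one (both C5 epimers), via lithium dienolate 19 (not isolated), via lithiated Michael adduct 20 (not isolated)
Conditions: LiN(iPr)2 (1.1 equiv), THF, −78 °C; then 18 (1.1 equiv), −78 °C to 0 °C; aq. NH4Cl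
Reagents that add atoms: none
Why: Proposed new method: LiN(iPr)2 removes a proton from the C7 methyl group, which is vinylogous to the ester through C7a=C3a, and the lithium dienolate 19 adds through C7 to the β-carbon of the vinyl sulfone (C6–C7 bond). The α-sulfonyl carbanion 20 then acylates the ester carbon C4 (C4–C5 bond) with loss of methoxide, a 6-exo-trig Dieckmann-type closure of ring A, and the lithium methoxide set free deprotonates the acidic β-keto sulfone, which pulls the sequence forward. The closest known reactions are the Michael–Dieckmann annulations of ester dienolates and ortho-toluate anions with acrylates and enones, and the acylation of α-sulfonyl carbanions by esters; their combination with a vinyl sulfone on a dihydrofuran ester is the untested part. No stereocentre of the target is formed: C5 arises as a labile mixture of epimers that is erased in step 13, and C2 with its side chain is a spectator. The step needs γ- over α-attack of the dienolate: α-attack at C3a would give a quaternary adduct that could only close a four-membered ring and should revert by retro-Michael reaction, whereas the γ-adduct is removed irreversibly by ring closure. Only a small excess of base is used so that no free amide is left to attack the vinyl sulfone.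

Step 13
Reactants: 21 (2S)-2-[(2S,5R,6S)-6,10-dimethyl-2,5,6-tris(triethylsilyloxy)undec-9-en-2-yl]-5-(phenylsulfonyl)-2,3,6,7-tetrahydro-1-benzofuran-4(5H)-one
Product: 22 (2S)-2-[(2S,5R,6S)-6,10-dimethyl-2,5,6-tris(triethylsilyloxy)undec-9-en-2-yl]-2,3,6,7-tetrahydro-1-benzofuran-4(5H)-one
Conditions: Al(Hg), THF/H2O (9:1), rt
Reagents that add atoms: none
Why: Reductive desulfonylation of the β-keto sulfone by electron transfer from aluminium amalgam cleaves the C5–S bond and, after protonation of the enolate, removes the undefined C5 centre without touching the vinylogous ester, the alkene or the silyl ethers.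

Step 14
Reactants: 22 (2S)-2-[(2S,5R,6S)-6,10-dimethyl-2,5,6-tris(triethylsilyloxy)undec-9-en-2-yl]-2,3,6,7-tetrahydro-1-benzofuran-4(5H)-one
Product: 23 (2S,5R)-5-hydroxy-2-[(2S,5R,6S)-6,10-dimethyl-2,5,6-tris(triethylsilyloxy)undec-9-en-2-yl]-2,3,6,7-tetrahydro-1-benzofuran-4(5H)-one
Conditions: KN(SiMe3)2, THF, −78 °C; then (+)-(camphorsulfonyl)oxaziridine, −78 °C; aq. NH4Cl
Reagents that add atoms: (+)-(camphorsulfonyl)oxaziridine, CC1(C)[C@@H]2CC[C@]13CS(=O)(=O)N4O[C@@]34C2
Why: Kinetic deprotonation of the vinylogous ester at C5 gives the cross-conjugated enolate, which is hydroxylated by the N-sulfonyloxaziridine; the camphor-derived reagent is the only source of facial bias because C2 is remote, and the (+)-enantiomer is chosen to favour the 5R epimer by analogy with endocyclic ketone enolates of the tetralone type, the C5 epimers being separable diastereomers.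

Step 15
Reactants: 23 (2S,5R)-5-hydroxy-2-[(2S,5R,6S)-6,10-dimethyl-2,5,6-tris(triethylsilyloxy)undec-9-en-2-yl]-2,3,6,7-tetrahydro-1-benzofuran-4(5H)-one
Product: 24 (2S,5R)-5-hydroxy-2-[(2S,5R,6S)-2,5,6-trihydroxy-6,10-dimethylundec-9-en-2-yl]-2,3,6,7-tetrahydro-1-benzofuran-4(5H)-one (CNP0125453.2)
Conditions: HF·pyridine, pyridine, THF, 0 °C to rt
Reagents that add atoms: none
Why: Fluoride-mediated cleavage of the three Si–O bonds under buffered, non-basic conditions should free the triol without epimerising the α-ketol at C5 or hydrolysing the vinylogous ester.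

**Compound list**

1 | geraniol | CC(C)=CCC/C(C)=C/CO | starting material
2 | (2R,3R)-2,3-epoxygeraniol | OC[C@H]1O[C@]1(C)CCC=C(C)C | intermediate
3 | (2R,3S)-3,7-dimethyloct-6-ene-1,2,3-triol | OC[C@@H](O)[C@@](C)(O)CCC=C(C)C | intermediate
4 | (2R,3S)-3,7-dimethyl-1,2,3-tris(triethylsilyloxy)oct-6-ene | CC[Si](CC)(CC)OC[C@@H](O[Si](CC)(CC)CC)[C@@](C)(O[Si](CC)(CC)CC)CCC=C(C)C | intermediate
5 | (2S,3S)-3,7-dimethyl-2,3-bis(triethylsilyloxy)oct-6-enal | O=C[C@@H](O[Si](CC)(CC)CC)[C@@](C)(O[Si](CC)(CC)CC)CCC=C(C)C | intermediate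
6 | (3R,4S)-4,8-dimethyl-3,4-bis(triethylsilyloxy)nona-1,7-diene | C=C[C@@H](O[Si](CC)(CC)CC)[C@@](C)(O[Si](CC)(CC)CC)CCC=C(C)C | intermediate
7 | but-2-yn-1-ol | CC#CCO | starting material
8 | sodium 2,2-bis(2-methoxyethoxy)-3-methyl-2,5-dihydro-1,2-oxaaluminol-2-uide (cyclic alkenylalanate) | CC1=CCO[Al-]1(OCCOC)OCCOC.[Na+] | intermediate (not isolated)
9 | (Z)-3-iodobut-2-en-1-ol | C/C(I)=C/CO | intermediate
10 | 9-[(3R,4S)-4,8-dimethyl-3,4-bis(triethylsilyloxy)non-7-en-1-yl]-9-borabicyclo[3.3.1]nonane | CC(C)=CCC[C@](C)(O[Si](CC)(CC)CC)[C@H](O[Si](CC)(CC)CC)CCB1C2CCCC1CCC2 | intermediate (not isolated)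
11 | (2Z,6R,7S)-3,7,11-trimethyl-6,7-bis(triethylsilyloxy)dodeca-2,10-dien-1-ol | CC(C)=CCC[C@](C)(O[Si](CC)(CC)CC)[C@H](O[Si](CC)(CC)CC)CC/C(C)=C\CO | intermediate
12 | (2R,3S,6R,7S)-2,3-epoxy-3,7,11-trimethyl-6,7-bis(triethylsilyloxy)dodec-10-en-1-ol | CC(C)=CCC[C@](C)(O[Si](CC)(CC)CC)[C@H](O[Si](CC)(CC)CC)CC[C@]1(C)O[C@@H]1CO | intermediate
13 | (2S,3S,6R,7S)-2,3-epoxy-1-iodo-3,7,11-trimethyl-6,7-bis(triethylsilyloxy)dodec-10-ene | CC(C)=CCC[C@](C)(O[Si](CC)(CC)CC)[C@H](O[Si](CC)(CC)CC)CC[C@]1(C)O[C@@H]1CI | intermediate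
14 | methyl acetoacetate | COC(=O)CC(C)=O | starting material
15 | methyl (4R,5S,8R,9S)-2-acetyl-4,5-epoxy-5,9,13-trimethyl-8,9-bis(triethylsilyloxy)tetradec-12-enoate (C2 epimers) | CC(C)=CCC[C@](C)(O[Si](CC)(CC)CC)[C@H](O[Si](CC)(CC)CC)CC[C@]1(C)O[C@@H]1CC(C(C)=O)C(=O)OC | intermediate (not isolated)
16 | methyl (5S)-5-[(2S,5R,6S)-2-hydroxy-6,10-dimethyl-5,6-bis(triethylsilyloxy)undec-9-en-2-yl]-2-methyl-4,5-dihydrofuran-3-carboxylate | CC(C)=CCC[C@](C)(O[Si](CC)(CC)CC)[C@H](O[Si](CC)(CC)CC)CC[C@](C)(O)[C@@H]1CC(C(=O)OC)=C(C)O1 | intermediate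
17 | methyl (5S)-2-methyl-5-[(2S,5R,6S)-6,10-dimethyl-2,5,6-tris(triethylsilyloxy)undec-9-en-2-yl]-4,5-dihydrofuran-3-carboxylate | CC(C)=CCC[C@](C)(O[Si](CC)(CC)CC)[C@H](O[Si](CC)(CC)CC)CC[C@](C)(O[Si](CC)(CC)CC)[C@@H]1CC(C(=O)OC)=C(C)O1 | intermediate (key-step precursor)
18 | phenyl vinyl sulfone | C=CS(=O)(=O)c1ccccc1 | starting material
19 | lithium dienolate of 17 (2-methylidene ester enolate) | CC(C)=CCC[C@](C)(O[Si](CC)(CC)CC)[C@H](O[Si](CC)(CC)CC)CC[C@](C)(O[Si](CC)(CC)CC)[C@@H]1CC(=C([O-])OC)C(=C)O1.[Li+] | intermediate (not isolated)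
20 | lithiated Michael adduct, methyl (5S)-2-[3-lithio-3-(phenylsulfonyl)propyl]-5-[(2S,5R,6S)-6,10-dimethyl-2,5,6-tris(triethylsilyloxy)undec-9-en-2-yl]-4,5-dihydrofuran-3-carboxylate | CC(C)=CCC[C@](C)(O[Si](CC)(CC)CC)[C@H](O[Si](CC)(CC)CC)CC[C@](C)(O[Si](CC)(CC)CC)[C@@H]1CC(C(=O)OC)=C(CC[CH-]S(=O)(=O)c2ccccc2)O1.[Li+] | intermediate (not isolated)
21 | (2S)-2-[(2S,5R,6S)-6,10-dimethyl-2,5,6-tris(triethylsilyloxy)undec-9-en-2-yl]-5-(phenylsulfonyl)-2,3,6,7-tetrahydro-1-benzofuran-4(5H)-one (C5 epimers) | CC(C)=CCC[C@](C)(O[Si](CC)(CC)CC)[C@H](O[Si](CC)(CC)CC)CC[C@](C)(O[Si](CC)(CC)CC)[C@@H]1CC2=C(CCC(S(=O)(=O)c3ccccc3)C2=O)O1 | intermediate (key-step product)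
22 | (2S)-2-[(2S,5R,6S)-6,10-dimethyl-2,5,6-tris(triethylsilyloxy)undec-9-en-2-yl]-2,3,6,7-tetrahydro-1-benzofuran-4(5H)-one | CC(C)=CCC[C@](C)(O[Si](CC)(CC)CC)[C@H](O[Si](CC)(CC)CC)CC[C@](C)(O[Si](CC)(CC)CC)[C@@H]1CC2=C(CCCC2=O)O1 | intermediate
23 | (2S,5R)-5-hydroxy-2-[(2S,5R,6S)-6,10-dimethyl-2,5,6-tris(triethylsilyloxy)undec-9-en-2-yl]-2,3,6,7-tetrahydro-1-benzofuran-4(5H)-one | CC(C)=CCC[C@](C)(O[Si](CC)(CC)CC)[C@H](O[Si](CC)(CC)CC)CC[C@](C)(O[Si](CC)(CC)CC)[C@@H]1CC2=C(CC[C@@H](O)C2=O)O1 | intermediate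
24 | (2S,5R)-5-hydroxy-2-[(2S,5R,6S)-2,5,6-trihydroxy-6,10-dimethylundec-9-en-2-yl]-2,3,6,7-tetrahydro-1-benzofuran-4(5H)-one | CC(C)=CCC[C@](C)(O)[C@H](O)CC[C@](C)(O)[C@@H]1CC2=C(CC[C@@H](O)C2=O)O1 | target

**Step count**

Total: 15 steps. Longest linear sequence: 14 steps (steps 1–5 and 7–15, from geraniol); step 6 is a one-step side branch.

**Steps most likely to fail, with fallbacks**

Step 12 (Proposed new method). The α-sulfonyl carbanion may be quenched by proton transfer before it closes ring A, the vinyl sulfone may oligomerise under anionic conditions, or the dienolate may react through its α-carbon. The fallback replaces the anionic cascade by a neutral cycloaddition of known type. It sets out from 17: deprotonation as before and O-silylation (LiN(iPr)2, Me3SiCl, THF, −78 °C) would give the silyl ketene acetal diene F1, an s-cis-locked diene carrying donors at C4 and C7a. Diels–Alder reaction of this diene with 18 (toluene, 80–110 °C) would give the cycloadduct F2; the donors direct C7 to the unsubstituted carbon and C4 to the sulfonyl-bearing carbon of the dienophile. Work-up with dilute aqueous acid or wet silica collapses the mixed ketal at C4 to the ketone, and the route is rejoined at 21.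

Step 10. Ring closure may take place through carbon (cyclopropane formation) instead of oxygen, the epoxide may be opened at the tertiary carbon to give a six-membered ring, or the acetoacetate may be alkylated twice. The fallback builds ring B from a terminal epoxide by hemiketalisation and dehydration instead. It sets out from 12: Payne rearrangement with trapping by thiophenoxide (PhSH, aq. NaOH, t-BuOH, 70 °C) would give the phenylthio diol F3, with C2' inverted and C3' retained. S-Methylation (Me3OBF4, CH2Cl2) would give the sulfonium salt F4, and base (NaH) would close the terminal epoxide F5. Opening of F5 at C1' by the sodium enolate of 14 (NaOMe, MeOH, reflux) and lactonisation would give the α-acetyl lactone F6. Acid-mediated acyl-lactone rearrangement (HCl in MeOH, rt) would give the dihydrofuran ester, with loss of the silyl ethers, as the triol ester F7. Silylation of all three hydroxyls (Et3SiOTf, 2,6-lutidine) rejoins the route at 17.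

Step 14. Oxygen transfer to the flat enolate may show poor facial selectivity because the only resident stereocentre near the ring is remote, and the α-ketol may epimerise under basic conditions. The fallback corrects C5 by SN2 inversion instead of relying on reagent control. It sets out from 22: hydroxylation with KN(SiMe3)2 and racemic trans-2-(phenylsulfonyl)-3-phenyloxaziridine would give 23 together with its separable 5S epimer F8. Mitsunobu reaction of F8 (4-nitrobenzoic acid, PPh3, diisopropyl azodicarboxylate) would give the inverted 5R 4-nitrobenzoate F9, and brief methanolysis (K2CO3, MeOH, 0 °C) rejoins the route at 23.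

**Further compounds**

F1 | step 12 | (5S)-3-[methoxy(trimethylsilyloxy)methylidene]-2-methylidene-5-[(2S,5R,6S)-6,10-dimethyl-2,5,6-tris(triethylsilyloxy)undec-9-en-2-yl]oxolane | CC(C)=CCC[C@](C)(O[Si](CC)(CC)CC)[C@H](O[Si](CC)(CC)CC)CC[C@](C)(O[Si](CC)(CC)CC)[C@@H]1CC(=C(OC)O[Si](C)(C)C)C(=C)O1
F2 | step 12 | (2S)-4-methoxy-5-(phenylsulfonyl)-4-(trimethylsilyloxy)-2-[(2S,5R,6S)-6,10-dimethyl-2,5,6-tris(triethylsilyloxy)undec-9-en-2-yl]-2,3,4,5,6,7-hexahydro-1-benzofuran | CC(C)=CCC[C@](C)(O[Si](CC)(CC)CC)[C@H](O[Si](CC)(CC)CC)CC[C@](C)(O[Si](CC)(CC)CC)[C@@H]1CC2=C(CCC(S(=O)(=O)c3ccccc3)C2(OC)O[Si](C)(C)C)O1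
F3 | step 10 | (2R,3S,6R,7S)-3,7,11-trimethyl-1-(phenylsulfanyl)-6,7-bis(triethylsilyloxy)dodec-10-ene-2,3-diol | CC(C)=CCC[C@](C)(O[Si](CC)(CC)CC)[C@H](O[Si](CC)(CC)CC)CC[C@](C)(O)[C@@H](O)CSc1ccccc1
F4 | step 10 | S-methylsulfonium tetrafluoroborate of F3 | CC(C)=CCC[C@](C)(O[Si](CC)(CC)CC)[C@H](O[Si](CC)(CC)CC)CC[C@](C)(O)[C@@H](O)C[S+](C)c1ccccc1.F[B-](F)(F)F
F5 | step 10 | (2S,3S,6R,7S)-1,2-epoxy-3,7,11-trimethyl-6,7-bis(triethylsilyloxy)dodec-10-en-3-ol | CC(C)=CCC[C@](C)(O[Si](CC)(CC)CC)[C@H](O[Si](CC)(CC)CC)CC[C@](C)(O)[C@@H]1CO1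
F6 | step 10 | (5S)-3-acetyl-5-[(2S,5R,6S)-2-hydroxy-6,10-dimethyl-5,6-bis(triethylsilyloxy)undec-9-en-2-yl]oxolan-2-one (C3 epimers) | CC(C)=CCC[C@](C)(O[Si](CC)(CC)CC)[C@H](O[Si](CC)(CC)CC)CC[C@](C)(O)[C@@H]1CC(C(C)=O)C(=O)O1
F7 | step 10 | methyl (5S)-2-methyl-5-[(2S,5R,6S)-2,5,6-trihydroxy-6,10-dimethylundec-9-en-2-yl]-4,5-dihydrofuran-3-carboxylate | CC(C)=CCC[C@](C)(O)[C@H](O)CC[C@](C)(O)[C@@H]1CC(C(=O)OC)=C(C)O1
F8 | step 14 | (2S,5S)-5-hydroxy-2-[(2S,5R,6S)-6,10-dimethyl-2,5,6-tris(triethylsilyloxy)undec-9-en-2-yl]-2,3,6,7-tetrahydro-1-benzofuran-4(5H)-one | CC(C)=CCC[C@](C)(O[Si](CC)(CC)CC)[C@H](O[Si](CC)(CC)CC)CC[C@](C)(O[Si](CC)(CC)CC)[C@@H]1CC2=C(CC[C@H](O)C2=O)O1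
F9 | step 14 | (2S,5R)-2-[(2S,5R,6S)-6,10-dimethyl-2,5,6-tris(triethylsilyloxy)undec-9-en-2-yl]-4-oxo-2,3,4,5,6,7-hexahydro-1-benzofuran-5-yl 4-nitrobenzoate | CC(C)=CCC[C@](C)(O[Si](CC)(CC)CC)[C@H](O[Si](CC)(CC)CC)CC[C@](C)(O[Si](CC)(CC)CC)[C@@H]1CC2=C(CC[C@@H](OC(=O)c3ccc(cc3)[N+](=O)[O-])C2=O)O1
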